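The route rests on cutting the C2–C3 bond of the dihydrobenzofuran and reading C2 (benzylic, O-bearing), C3 (with its CO2H), arene carbon C3a and the side-chain carbon on C4 as a 3-aryl-1-oxoisochromane-4-carboxylic acid. One squaramide-catalysed aldol–lactonisation of a homophthalic anhydride with 3,4-bis(benzyloxy)benzaldehyde forms that bond, fixes C3, and delivers the C3 acid and the C4 carbonyl carbon already differentiated. The anhydride carries a benzyl ether on the future C7 oxygen and a MOM ether on the future O1, so that acid later frees this phenol and transfers C2 from the lactone oxygen to it. Wittig coupling with a danshensu-derived phosphorane and BCl3 debenzylation complete the target.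

Key step: step 6

Assumption: the quinidine-derived squaramide is taken to expose the enolate face that leads to the (4S) acid 11; if a test run shows the opposite sense, the quinine-derived pseudoenantiomer replaces it and nothing else changes.

Step 1
Reactants: 1 4-(benzyloxy)-3-hydroxybenzaldehyde
Product: 2 4-(benzyloxy)-2-bromo-3-hydroxybenzaldehyde
Conditions: Br2 (1.05 equiv), NaOAc, Fe powder (cat.), AcOH, 15–20 °C
Reagents that add atoms: bromine, BrBr
Why: Electrophilic aromatic bromination in which the free 3-OH directs the halogen to the position between itself and the formyl group, as in the standard bromination of isovanillin, while NaOAc buffers the HBr and spares the benzyl ether.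

Step 2
Reactants: 2 4-(benzyloxy)-2-bromo-3-hydroxybenzaldehyde
Product: 3 4-(benzyloxy)-2-bromo-3-(methoxymethoxy)benzaldehyde
Conditions: MOMCl, i-Pr2NEt, CH2Cl2, 0 °C → rt
Reagents that add atoms: chloromethyl methyl ether, COCCl
Why: O-alkylation of the acidic, bromine-flanked phenol with an α-chloro ether (acetal protection) is fast and meets no competing nucleophile.

Step 3
Reactants: 3 4-(benzyloxy)-2-bromo-3-(methoxymethoxy)benzaldehyde
Product: 4 4-(benzyloxy)-2-bromo-3-(methoxymethoxy)benzoic acid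
Conditions: NaClO2, NaH2PO4, 2-methyl-2-butene, t-BuOH/H2O, rt
Reagents that add atoms: sodium chlorite, [Na+].[O-]Cl=O
Why: Pinnick oxidation converts the aldehyde to the acid at about pH 4, mild enough for the MOM acetal and the benzyl ether, with the alkene scavenging HOCl.

Step 4
Reactants: 4 4-(benzyloxy)-2-bromo-3-(methoxymethoxy)benzoic acid; 5 ethyl acetoacetate
Product: 8 4-(benzyloxy)-2-(carboxymethyl)-3-(methoxymethoxy)benzoic acid, via aryl acetoacetate 6 (not isolated), via monoethyl homophthalate 7 (not isolated)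
Conditions: CuBr (10 mol%), NaOEt (3.5 equiv), EtOH, 78 °C; then 2 M aq NaOH, 50 °C; then 1 M HCl to pH 3, 0 °C
Reagents that add atoms: sodium hydroxide, [Na+].[OH-]
Why: Hurtley reaction, in which the ortho carboxylate delivers copper to the C–Br bond so that the acetoacetate carbanion is arylated even at this doubly flanked carbon; ethoxide then removes the acetyl group by retro-Claisen cleavage and hydroxide saponifies the ester, so no acidic decarboxylation threatens the MOM ether.

Step 5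
Reactants: 8 4-(benzyloxy)-2-(carboxymethyl)-3-(methoxymethoxy)benzoic acid
Product: 9 6-(benzyloxy)-5-(methoxymethoxy)isochromane-1,3-dione
Conditions: Ac2O (2 equiv), toluene, 70 °C; evaporate
Reagents that add atoms: none
Why: Cyclodehydration of the 1,5-diacid with acetic anhydride is the standard preparation of homophthalic anhydrides and runs without strong acid, so the MOM ether stays.

Step 6
Reactants: 9 6-(benzyloxy)-5-(methoxymethoxy)isochromane-1,3-dione; 10 3,4-bis(benzyloxy)benzaldehyde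
Product: 11 (3S,4S)-6-(benzyloxy)-3-[3,4-bis(benzyloxy)phenyl]-5-(methoxymethoxy)-1-oxo-3,4-dihydro-1H-isochromene-4-carboxylic acid
Conditions: N-[3,5-bis(trifluoromethyl)phenyl]-N'-(9-deoxy-epi-quinidin-9-yl)squaramide (5–10 mol%), MTBE, −15 °C
Reagents that add atoms: none
Why: The quinuclidine nitrogen of the catalyst removes a proton from the acidic benzylic CH2 (C4) of 9 while the squaramide N–H bonds hold aldehyde 10, so the enol adds to the formyl carbon and the alkoxide then acylates itself on the aryl-bound C1 carbonyl, opening the anhydride and releasing the C4 carboxylate. This is the established bifunctional-amine-catalysed formal (4+2) cycloaddition of enolisable homophthalic anhydrides with aromatic aldehydes to trans-3-aryl-1-oxoisochromane-4-carboxylic acids. The one new ring, the δ-lactone, closes by 6-exo-trig acyl transfer of the aldolate oxygen to C1. Lactone C4 (C3 of the target) is set by the enolate face left open in the ion pair with the protonated quinuclidine, and lactone C3 (C2 of the target) by the aldehyde face held on the squaramide, the anti approach giving the trans acid. The step needs only high face selectivity at C4, because the benzylic C3–O bond is re-formed later, and site selectivity for C1 over the C3 carbonyl of the anhydride, which the substrate secures because attack at C3 would give a four-membered lactone.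

Step 7
Reactants: 11 (3S,4S)-6-(benzyloxy)-3-[3,4-bis(benzyloxy)phenyl]-5-(methoxymethoxy)-1-oxo-3,4-dihydro-1H-isochromene-4-carboxylic acid
Product: 12 benzyl (3S,4S)-6-(benzyloxy)-3-[3,4-bis(benzyloxy)phenyl]-5-(methoxymethoxy)-1-oxo-3,4-dihydro-1H-isochromene-4-carboxylate
Conditions: BnBr (1.1 equiv), KHCO3 (1.2 equiv), DMF, 0 °C → rt
Reagents that add atoms: benzyl bromide, BrCc1ccccc1
Why: SN2 O-alkylation of the carboxylate; bicarbonate is too weak a base to remove the C4 proton of the product ester, so neither epimerisation nor β-elimination of the lactone carboxylate is expected.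

Step 8
Reactants: 12 benzyl (3S,4S)-6-(benzyloxy)-3-[3,4-bis(benzyloxy)phenyl]-5-(methoxymethoxy)-1-oxo-3,4-dihydro-1H-isochromene-4-carboxylate
Product: 14 (2S,3S)-7-(benzyloxy)-3-[(benzyloxy)carbonyl]-2-[3,4-bis(benzyloxy)phenyl]-2,3-dihydro-1-benzofuran-4-carboxylic acid, via phenol lactone 13 (not isolated)
Conditions: TFA/CH2Cl2 (1:3), H2O (3 equiv), 0 °C → rt
Reagents that add atoms: none
Why: Proposed new method: TFA first hydrolyses the MOM acetal to phenol 13 and then protonates the lactone carbonyl so that the 3,4-bis(benzyloxy)benzylic C–O bond ionises, as in the acidolysis of p-alkoxybenzyl esters, and the freed phenol on the neighbouring arene carbon captures the cation in a 5-exo closure, the closest known reaction being the acid-mediated cyclisation of 1-aryl-2-(2-hydroxyaryl)ethanols to 2-aryl-2,3-dihydrobenzofurans; C2 should form trans to the untouched C3 ester because closure is reversible and the cis isomer eclipses aryl and ester, and the carboxylic acid set free is a poorer nucleophile and a better leaving group than the phenol.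

Step 9
Reactants: 14 (2S,3S)-7-(benzyloxy)-3-[(benzyloxy)carbonyl]-2-[3,4-bis(benzyloxy)phenyl]-2,3-dihydro-1-benzofuran-4-carboxylic acid
Product: 15 benzyl (2S,3S)-7-(benzyloxy)-2-[3,4-bis(benzyloxy)phenyl]-4-(hydroxymethyl)-2,3-dihydro-1-benzofuran-3-carboxylate
Conditions: BH3·THF (2.5 equiv), THF, 0 °C → rt; MeOH quench
Reagents that add atoms: none
Why: Chemoselective borane reduction of a carboxylic acid through its acyloxyborane leaves the benzyl ester, the benzyl ethers and both stereocentres untouched and uses no base.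

Step 10
Reactants: 15 benzyl (2S,3S)-7-(benzyloxy)-2-[3,4-bis(benzyloxy)phenyl]-4-(hydroxymethyl)-2,3-dihydro-1-benzofuran-3-carboxylate
Product: 16 benzyl (2S,3S)-7-(benzyloxy)-2-[3,4-bis(benzyloxy)phenyl]-4-formyl-2,3-dihydro-1-benzofuran-3-carboxylate
Conditions: activated MnO2 (15 equiv), CH2Cl2, rt
Reagents that add atoms: none
Why: Heterogeneous MnO2 oxidation of an electron-rich benzylic alcohol stops at the aldehyde under neutral conditions that do not touch the base-sensitive C3–H.

Step 11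
Reactants: 17 sodium (2R)-3-(3,4-dihydroxyphenyl)-2-hydroxypropanoate (danshensu sodium salt)
Product: 18 methyl (2R)-3-(3,4-dihydroxyphenyl)-2-hydroxypropanoate
Conditions: HCl in MeOH (1.25 M), rt
Reagents that add atoms: methanol, CO
Why: Fischer esterification, in which the α-hydroxy stereocentre is not enolised under acidic conditions.

Step 12
Reactants: 18 methyl (2R)-3-(3,4-dihydroxyphenyl)-2-hydroxypropanoate
Product: 19 methyl (2R)-3-[3,4-bis(benzyloxy)phenyl]-2-hydroxypropanoate
Conditions: BnBr (2.2 equiv), K2CO3 (2.5 equiv), acetone, 50 °C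
Reagents that add atoms: benzyl bromide, BrCc1ccccc1
Why: Williamson etherification in which carbonate ionises only the two phenols, so the secondary alcohol stays free and the stereocentre is untouched.

Step 13
Reactants: 19 methyl (2R)-3-[3,4-bis(benzyloxy)phenyl]-2-hydroxypropanoate
Product: 20 methyl (2R)-3-[3,4-bis(benzyloxy)phenyl]-2-[(bromoacetyl)oxy]propanoate
Conditions: BrCH2COBr (1.2 equiv), 2,6-lutidine, CH2Cl2, −20 → 0 °C
Reagents that add atoms: bromoacetyl bromide, BrCC(Br)=O
Why: Acylation of the secondary alcohol by an acid bromide, with a hindered pyridine base that does not quaternise with the bromoacetate formed.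

Step 14
Reactants: 20 methyl (2R)-3-[3,4-bis(benzyloxy)phenyl]-2-[(bromoacetyl)oxy]propanoate
Product: 22 methyl (2R)-3-[3,4-bis(benzyloxy)phenyl]-2-{[(triphenyl-λ5-phosphanylidene)acetyl]oxy}propanoate, via phosphonium bromide 21 (not isolated)
Conditions: PPh3, toluene, rt; then aq Na2CO3/CH2Cl2, 0 °C
Reagents that add atoms: triphenylphosphine, c1ccc(cc1)P(c1ccccc1)c1ccccc1
Why: SN2 quaternisation of PPh3 by the α-bromo ester followed by deprotonation gives the ester-stabilised ylide, which is stable enough to be isolated and stored cold.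

Step 15
Reactants: 16 benzyl (2S,3S)-7-(benzyloxy)-2-[3,4-bis(benzyloxy)phenyl]-4-formyl-2,3-dihydro-1-benzofuran-3-carboxylate; 22 methyl (2R)-3-[3,4-bis(benzyloxy)phenyl]-2-{[(triphenyl-λ5-phosphanylidene)acetyl]oxy}propanoate
Product: 23 benzyl (2S,3S)-7-(benzyloxy)-2-[3,4-bis(benzyloxy)phenyl]-4-[(1E)-3-{[(2R)-3-[3,4-bis(benzyloxy)phenyl]-1-methoxy-1-oxopropan-2-yl]oxy}-3-oxoprop-1-en-1-yl]-2,3-dihydro-1-benzofuran-3-carboxylate
Conditions: toluene, 50 °C
Reagents that add atoms: none
Why: Wittig olefination with a stabilised ylide is E-selective and runs without added base, so the acidic C3–H and the three stereocentres are not touched.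

Step 16
Reactants: 23 benzyl (2S,3S)-7-(benzyloxy)-2-[3,4-bis(benzyloxy)phenyl]-4-[(1E)-3-{[(2R)-3-[3,4-bis(benzyloxy)phenyl]-1-methoxy-1-oxopropan-2-yl]oxy}-3-oxoprop-1-en-1-yl]-2,3-dihydro-1-benzofuran-3-carboxylate
Product: 24 (2S,3S)-4-[(1E)-3-{[(2R)-3-(3,4-dihydroxyphenyl)-1-methoxy-1-oxopropan-2-yl]oxy}-3-oxoprop-1-en-1-yl]-2-(3,4-dihydroxyphenyl)-7-hydroxy-2,3-dihydro-1-benzofuran-3-carboxylic acid
Conditions: BCl3 (1 M in CH2Cl2, 12 equiv), pentamethylbenzene (18 equiv), CH2Cl2, −78 → −30 °C; MeOH quench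
Reagents that add atoms: none
Why: Lewis-acid debenzylation with BCl3 and pentamethylbenzene as a non-basic benzyl-cation trap should remove the five aryl benzyl ethers and the benzyl ester at low temperature, while the methyl ester, the enoate (which hydrogenolysis would reduce) and the stereocentres persist.

Compound list

1 | 4-(benzyloxy)-3-hydroxybenzaldehyde | O=Cc1ccc(OCc2ccccc2)c(O)c1 | starting material
2 | 4-(benzyloxy)-2-bromo-3-hydroxybenzaldehyde | O=Cc1ccc(OCc2ccccc2)c(O)c1Br | intermediate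
3 | 4-(benzyloxy)-2-bromo-3-(methoxymethoxy)benzaldehyde | O=Cc1ccc(OCc2ccccc2)c(OCOC)c1Br | intermediate
4 | 4-(benzyloxy)-2-bromo-3-(methoxymethoxy)benzoic acid | OC(=O)c1ccc(OCc2ccccc2)c(OCOC)c1Br | intermediate
5 | ethyl acetoacetate | CCOC(=O)CC(C)=O | starting material
6 | 4-(benzyloxy)-2-(1-ethoxy-1,3-dioxobutan-2-yl)-3-(methoxymethoxy)benzoic acid | OC(=O)c1ccc(OCc2ccccc2)c(OCOC)c1C(C(C)=O)C(=O)OCC | intermediate (not isolated)
7 | 4-(benzyloxy)-2-(2-ethoxy-2-oxoethyl)-3-(methoxymethoxy)benzoic acid | OC(=O)c1ccc(OCc2ccccc2)c(OCOC)c1CC(=O)OCC | intermediate (not isolated)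
8 | 4-(benzyloxy)-2-(carboxymethyl)-3-(methoxymethoxy)benzoic acid | OC(=O)Cc1c(OCOC)c(OCc2ccccc2)ccc1C(=O)O | intermediate
9 | 6-(benzyloxy)-5-(methoxymethoxy)isochromane-1,3-dione | O=C1Cc2c(OCOC)c(OCc3ccccc3)ccc2C(=O)O1 | intermediate
10 | 3,4-bis(benzyloxy)benzaldehyde | O=Cc1ccc(OCc2ccccc2)c(OCc2ccccc2)c1 | starting material
11 | (3S,4S)-6-(benzyloxy)-3-[3,4-bis(benzyloxy)phenyl]-5-(methoxymethoxy)-1-oxo-3,4-dihydro-1H-isochromene-4-carboxylic acid | O=C(O)[C@@H]1[C@@H](c3ccc(OCc4ccccc4)c(OCc4ccccc4)c3)OC(=O)c2ccc(OCc4ccccc4)c(OCOC)c21 | intermediate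
12 | benzyl (3S,4S)-6-(benzyloxy)-3-[3,4-bis(benzyloxy)phenyl]-5-(methoxymethoxy)-1-oxo-3,4-dihydro-1H-isochromene-4-carboxylate | O=C(OCc5ccccc5)[C@@H]1[C@@H](c3ccc(OCc4ccccc4)c(OCc4ccccc4)c3)OC(=O)c2ccc(OCc4ccccc4)c(OCOC)c21 | intermediate
13 | benzyl (3S,4S)-6-(benzyloxy)-3-[3,4-bis(benzyloxy)phenyl]-5-hydroxy-1-oxo-3,4-dihydro-1H-isochromene-4-carboxylate | O=C(OCc5ccccc5)[C@@H]1[C@@H](c3ccc(OCc4ccccc4)c(OCc4ccccc4)c3)OC(=O)c2ccc(OCc4ccccc4)c(O)c21 | intermediate (not isolated)
14 | (2S,3S)-7-(benzyloxy)-3-[(benzyloxy)carbonyl]-2-[3,4-bis(benzyloxy)phenyl]-2,3-dihydro-1-benzofuran-4-carboxylic acid | OC(=O)c1ccc(OCc2ccccc2)c2c1[C@H](C(=O)OCc1ccccc1)[C@@H](c1ccc(OCc3ccccc3)c(OCc3ccccc3)c1)O2 | intermediate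
15 | benzyl (2S,3S)-7-(benzyloxy)-2-[3,4-bis(benzyloxy)phenyl]-4-(hydroxymethyl)-2,3-dihydro-1-benzofuran-3-carboxylate | OCc1ccc(OCc2ccccc2)c2c1[C@H](C(=O)OCc1ccccc1)[C@@H](c1ccc(OCc3ccccc3)c(OCc3ccccc3)c1)O2 | intermediate
16 | benzyl (2S,3S)-7-(benzyloxy)-2-[3,4-bis(benzyloxy)phenyl]-4-formyl-2,3-dihydro-1-benzofuran-3-carboxylate | O=Cc1ccc(OCc2ccccc2)c2c1[C@H](C(=O)OCc1ccccc1)[C@@H](c1ccc(OCc3ccccc3)c(OCc3ccccc3)c1)O2 | intermediate
17 | sodium (2R)-3-(3,4-dihydroxyphenyl)-2-hydroxypropanoate | [Na+].[O-]C(=O)[C@@H](Cc1ccc(O)c(O)c1)O | starting material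
18 | methyl (2R)-3-(3,4-dihydroxyphenyl)-2-hydroxypropanoate | COC(=O)[C@@H](Cc1ccc(O)c(O)c1)O | intermediate
19 | methyl (2R)-3-[3,4-bis(benzyloxy)phenyl]-2-hydroxypropanoate | COC(=O)[C@@H](Cc1ccc(OCc2ccccc2)c(OCc2ccccc2)c1)O | intermediate
20 | methyl (2R)-3-[3,4-bis(benzyloxy)phenyl]-2-[(bromoacetyl)oxy]propanoate | COC(=O)[C@@H](Cc1ccc(OCc2ccccc2)c(OCc2ccccc2)c1)OC(=O)CBr | intermediate
21 | (2-{[(2R)-3-[3,4-bis(benzyloxy)phenyl]-1-methoxy-1-oxopropan-2-yl]oxy}-2-oxoethyl)triphenylphosphonium bromide | COC(=O)[C@@H](Cc1ccc(OCc2ccccc2)c(OCc2ccccc2)c1)OC(=O)C[P+](c1ccccc1)(c1ccccc1)c1ccccc1.[Br-] | intermediate (not isolated)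
22 | methyl (2R)-3-[3,4-bis(benzyloxy)phenyl]-2-{[(triphenyl-λ5-phosphanylidene)acetyl]oxy}propanoate | COC(=O)[C@@H](Cc1ccc(OCc2ccccc2)c(OCc2ccccc2)c1)OC(=O)C=P(c1ccccc1)(c1ccccc1)c1ccccc1 | intermediate
23 | benzyl (2S,3S)-7-(benzyloxy)-2-[3,4-bis(benzyloxy)phenyl]-4-[(1E)-3-{[(2R)-3-[3,4-bis(benzyloxy)phenyl]-1-methoxy-1-oxopropan-2-yl]oxy}-3-oxoprop-1-en-1-yl]-2,3-dihydro-1-benzofuran-3-carboxylate | COC(=O)[C@@H](Cc1ccc(OCc2ccccc2)c(OCc2ccccc2)c1)OC(=O)/C=C/c1ccc(OCc2ccccc2)c2c1[C@H](C(=O)OCc1ccccc1)[C@@H](c1ccc(OCc3ccccc3)c(OCc3ccccc3)c1)O2 | intermediate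
24 | (2S,3S)-4-[(1E)-3-{[(2R)-3-(3,4-dihydroxyphenyl)-1-methoxy-1-oxopropan-2-yl]oxy}-3-oxoprop-1-en-1-yl]-2-(3,4-dihydroxyphenyl)-7-hydroxy-2,3-dihydro-1-benzofuran-3-carboxylic acid | COC(=O)[C@@H](Cc1ccc(O)c(O)c1)OC(=O)/C=C/c1ccc(O)c2c1[C@H](C(=O)O)[C@@H](c1ccc(O)c(O)c1)O2 | target

Total step count: 16. Longest linear sequence: 12 steps (steps 1–10, 15 and 16).

Steps most likely to fail

1. Step 8 (lactone-to-ether ring switch). What may go wrong: the benzylic cation may lose the C3 proton and drain into a stilbene, or it may return to the lactone faster than the phenol captures it, so that the equilibrium stays on the lactone side. Fallback, using the established rhodium-carbenoid benzylic C–H insertion: it sets out from bromophenol 2, which is O-alkylated with commercial 3,4-bis(benzyloxy)benzyl chloride (K2CO3, KI, DMF) to 4-(benzyloxy)-3-{[3,4-bis(benzyloxy)phenyl]methoxy}-2-bromobenzaldehyde F1. The aldehyde is masked with ethylene glycol (TsOH, toluene, water removal) as 2-[4-(benzyloxy)-3-{[3,4-bis(benzyloxy)phenyl]methoxy}-2-bromophenyl]-1,3-dioxolane F2. Pd-catalysed coupling with the zinc enolate BrZnCH2CO2Bn (Pd(dba)2, Q-phos, THF) gives benzyl 2-[3-(benzyloxy)-2-{[3,4-bis(benzyloxy)phenyl]methoxy}-6-(1,3-dioxolan-2-yl)phenyl]acetate F3. Diazo transfer (4-acetamidobenzenesulfonyl azide, DBU, MeCN) gives benzyl 2-diazo-2-[3-(benzyloxy)-2-{[3,4-bis(benzyloxy)phenyl]methoxy}-6-(1,3-dioxolan-2-yl)phenyl]acetate F4. Rh2(S-DOSP)4, or its mirror image if that is the one that sets C2 as S, inserts the carbenoid into the benzylic C–H bond of the ether to give benzyl (2S,3R)-7-(benzyloxy)-2-[3,4-bis(benzyloxy)phenyl]-4-(1,3-dioxolan-2-yl)-2,3-dihydro-1-benzofuran-3-carboxylate F5. DBU epimerises C3 to benzyl (2S,3S)-7-(benzyloxy)-2-[3,4-bis(benzyloxy)phenyl]-4-(1,3-dioxolan-2-yl)-2,3-dihydro-1-benzofuran-3-carboxylate F6, and PPTS in wet acetone frees the aldehyde, so the route is rejoined at 16.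

2. Step 6 (key step). What may go wrong: face discrimination at the enolate carbon may be eroded by the neighbouring MOM ether, and addition to the electron-rich aldehyde may be slow enough for the acid centre to epimerise. Fallback, by resolution instead of asymmetric catalysis: it sets out from 9 and 10, which are combined with i-Pr2NEt in CH2Cl2 at rt to give the racemic trans acid. This is 11 together with its mirror image (3R,4R)-6-(benzyloxy)-3-[3,4-bis(benzyloxy)phenyl]-5-(methoxymethoxy)-1-oxo-3,4-dihydro-1H-isochromene-4-carboxylic acid F7. Crystallisation with 1-phenylethylamine, used as the enantiomer that gives the less soluble salt of 11, should give 1-phenylethanaminium (3S,4S)-6-(benzyloxy)-3-[3,4-bis(benzyloxy)phenyl]-5-(methoxymethoxy)-1-oxo-3,4-dihydro-1H-isochromene-4-carboxylate F8. Cold dilute HCl then returns 11.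

3. Step 4 (copper-mediated arylation). What may go wrong: copper insertion at a bromide flanked by two ortho substituents may be slow, so that hydrodebromination or substitution by ethoxide takes over. Fallback, by palladium catalysis on the ester: it sets out from 4, which is converted with MeI and K2CO3 in DMF into methyl 4-(benzyloxy)-2-bromo-3-(methoxymethoxy)benzoate F9. Arylation of dimethyl malonate (Pd2(dba)3, P(t-Bu)3·HBF4, K3PO4, toluene, 80 °C) gives dimethyl 2-[3-(benzyloxy)-6-(methoxycarbonyl)-2-(methoxymethoxy)phenyl]propanedioate F10. Saponification with aq NaOH, acidification to pH 3 and warming in dioxane (decarboxylation) then give 8.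

Further compounds

F1 | step 8 | 4-(benzyloxy)-3-{[3,4-bis(benzyloxy)phenyl]methoxy}-2-bromobenzaldehyde | O=Cc1ccc(OCc2ccccc2)c(OCc2ccc(OCc3ccccc3)c(OCc3ccccc3)c2)c1Br
F2 | step 8 | 2-[4-(benzyloxy)-3-{[3,4-bis(benzyloxy)phenyl]methoxy}-2-bromophenyl]-1,3-dioxolane | Brc1c(C2OCCO2)ccc(OCc2ccccc2)c1OCc1ccc(OCc2ccccc2)c(OCc2ccccc2)c1
F3 | step 8 | benzyl 2-[3-(benzyloxy)-2-{[3,4-bis(benzyloxy)phenyl]methoxy}-6-(1,3-dioxolan-2-yl)phenyl]acetate | O=C(Cc1c(C2OCCO2)ccc(OCc2ccccc2)c1OCc1ccc(OCc2ccccc2)c(OCc2ccccc2)c1)OCc1ccccc1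
F4 | step 8 | benzyl 2-diazo-2-[3-(benzyloxy)-2-{[3,4-bis(benzyloxy)phenyl]methoxy}-6-(1,3-dioxolan-2-yl)phenyl]acetate | [N-]=[N+]=C(c1c(C2OCCO2)ccc(OCc2ccccc2)c1OCc1ccc(OCc2ccccc2)c(OCc2ccccc2)c1)C(=O)OCc1ccccc1
F5 | step 8 | benzyl (2S,3R)-7-(benzyloxy)-2-[3,4-bis(benzyloxy)phenyl]-4-(1,3-dioxolan-2-yl)-2,3-dihydro-1-benzofuran-3-carboxylate | C1COC(O1)c1ccc(OCc2ccccc2)c2c1[C@@H](C(=O)OCc1ccccc1)[C@@H](c1ccc(OCc3ccccc3)c(OCc3ccccc3)c1)O2
F6 | step 8 | benzyl (2S,3S)-7-(benzyloxy)-2-[3,4-bis(benzyloxy)phenyl]-4-(1,3-dioxolan-2-yl)-2,3-dihydro-1-benzofuran-3-carboxylate | C1COC(O1)c1ccc(OCc2ccccc2)c2c1[C@H](C(=O)OCc1ccccc1)[C@@H](c1ccc(OCc3ccccc3)c(OCc3ccccc3)c1)O2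
F7 | step 6 | (3R,4R)-6-(benzyloxy)-3-[3,4-bis(benzyloxy)phenyl]-5-(methoxymethoxy)-1-oxo-3,4-dihydro-1H-isochromene-4-carboxylic acid | O=C(O)[C@H]1[C@H](c3ccc(OCc4ccccc4)c(OCc4ccccc4)c3)OC(=O)c2ccc(OCc4ccccc4)c(OCOC)c21
F8 | step 6 | 1-phenylethanaminium (3S,4S)-6-(benzyloxy)-3-[3,4-bis(benzyloxy)phenyl]-5-(methoxymethoxy)-1-oxo-3,4-dihydro-1H-isochromene-4-carboxylate (one enantiomer of the amine, whose configuration the SMILES omits) | CC([NH3+])c1ccccc1.[O-]C(=O)[C@@H]1[C@@H](c3ccc(OCc4ccccc4)c(OCc4ccccc4)c3)OC(=O)c2ccc(OCc4ccccc4)c(OCOC)c21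
F9 | step 4 | methyl 4-(benzyloxy)-2-bromo-3-(methoxymethoxy)benzoate | COC(=O)c1ccc(OCc2ccccc2)c(OCOC)c1Br
F10 | step 4 | dimethyl 2-[3-(benzyloxy)-6-(methoxycarbonyl)-2-(methoxymethoxy)phenyl]propanedioate | COC(=O)c1ccc(OCc2ccccc2)c(OCOC)c1C(C(=O)OC)C(=O)OC
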